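**Easy step.** The bench habit carries a plateau percentage over from the nearest run, which would give the flask the 60.1% of target that the theta run holds at its last reading. The zeta run, with the same enzyme, ends at 37.9%, so the percentage does not carry over: from theta to zeta the charge rises by a factor of 1.59, and the percentage falls by a factor of 1.59.

| setting | theta | zeta | flask |
|---|---|---|---|
| solid substrate | 29 mM | 46 mM | 21 mM |
| enzyme | 0.12 µM | 0.12 µM | 0.12 µM |
| remark | run made earlier | run made earlier |  |
| time |  |  | 20 min |

| run | time / min | solid substrate / % | target / % |
|---|---|---|---|
| theta | 3.00 | 38.2 | 58.3 |
| theta | 6.00 | 35.7 | 60.0 |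
| theta | 10.0 | 35.5 | 60.5 |
| theta | 12.0 | 35.4 | 60.2 |
| theta | 15.0 | 36.0 | 60.1 |
| zeta | 1.33 | 78.1 | 20.5 |
| zeta | 4.00 | 60.3 | 37.2 |
| zeta | 8.00 | 59.2 | 37.4 |
| zeta | 12.0 | 59.3 | 37.8 |
| zeta | 15.0 | 59.8 | 37.9 |

(readings scatter by 0.3 percentage points)

- given per volume of solution although it is solid: solid substrate
- the numbers in the tables scatter by 0.3 percentage points (one standard deviation)
- at the start none of the solid substrate is in solution
- what has only dissolved of solid substrate counts as not reacted

* part of the solid substrate that has turned into other species by 20 min (what has only dissolved does not count)
* the target standing at 20 min, as a percentage of the solid substrate charged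
* amount of target if the flask were left three thousand times as long, in percent of the solid substrate charged

**Fixed amount.** Last plateau share times charge reads 17.4 mM of target in theta and 17.4 mM in zeta, and this amount at 0.12 µM of enzyme, the ceiling, reads like a total turnover number times the enzyme charge. Theta stands flat from 6.00 min to 15.0 min, so the asked time should lie on the plateau, and the ceiling over the charge puts the flask, with the same enzyme, at 83.0%.

**The border.** A ceiling reaches no further than the charge. The theta columns also fall short of the whole charge by 1.13 mM, and the zeta columns by 1.06 mM, which the reckoning here reads as dissolved solid substrate. Ceiling and gap together take 88.4% of the flask's charge, less than the whole, so solid should remain. Dissolved material counts as unreacted, so this reckoning puts conversion, target and long standing all at 83.0%.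

**The forecast.** It reads the gap as "a parallel by-product" and gives 88% conversion, 82% target and 82.5% on long standing, parting from the reckoning here on conversion.

**The flask.** Against the ceiling's 83.0%, the flask gives 82.9% conversion, 82.9% target and 82.9% on long standing, with 10.9% solid substrate and 6.19% starting material at 20.0 min.

    starting material + enzyme ⇌ complex (K = 130 M⁻¹, k = 3.14 × 10⁷ M⁻¹ s⁻¹)
    complex → enzyme + target (k = 29800 s⁻¹)
    solid substrate ⇌ starting material, rate k3*(cs3 - [starting material]) while solid is left; crystals form when [starting material] > cs3 (solubility = 1.30 mM, k = 0.129 s⁻¹)
    target + complex → spent catalyst (k = 23.6 M⁻¹ s⁻¹)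

**Neighbouring flask.** With 84 mM of solid substrate and all else held, the ceiling over the charge gives 20.7%. That flask gives 20.7% of target and 20.7% conversion at 20.0 min, with spent catalyst at 100% of the catalyst charged, and 79% of its charge is still there, solid or dissolved.

All runs are calculated with made-up constants; noise was put on by code.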